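**Remarks on assumptions**
- Atoms are numbered C1 (lactone carbonyl) to C20 along the chain of the target, and this numbering is kept for all intermediates; TBS = tert-butyldimethylsilyl, Ipc = isopinocampheyl.
- The target is treated as the enol (4-hydroxy) tautomer of a β-keto-δ-lactone; the keto lactone formed in the last step is assumed to tautomerise to it spontaneously.
- The (R)-half-ester 1 is assumed to be bought as such (it is an intermediate of statin manufacture, where it is made by desymmetrising methanolysis of 3-silyloxyglutaric anhydride); this shortens the way to the precursor of the key step.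

## Analysis of the target

The target 22 is an unbranched C20 chain whose C1–C5 end is closed into a 4-hydroxy-5,6-dihydro-2H-pyran-2-one (ring O–C1(=O)–C2H=C3(OH)–C4H2–C5H), while C6–C20 stays open and carries secondary hydroxyls on C7, C9 and C11 and a nonyl tail (C12–C20). There are four stereocentres, all oxygen-bearing and 1,3-related: C5 (R), C7 (R), C9 (S) and C11 (S); in the zigzag drawing C5/C7 are syn, C7/C9 anti and C9/C11 syn. Only CH2 groups lie between them and the pattern does not repeat, so each relationship has to come from reagent control or from relay by a neighbouring oxygen, not from one iterated protocol. The sensitive part is the vinylogous acid: its open β-keto acid form decarboxylates, β-oxygenated carbonyl arrays eliminate or undergo retro-aldol cleavage under base, and in any open-chain precursor the C7 hydroxyl can add to the C3 ketone. The two chain ends are different, so they are best introduced already differentiated. The strategy rests on C7 and C11: they are 1,5-related carbinols separated by C8, C9 and C10, and if C9 is taken back to an sp2 carbon of an E C8=C9 double bond they become the two carbinols of an (E)-1,5-anti-2-ene-1,5-diol, the pattern left when a three-carbon bifunctional allyl unit adds to two aldehydes in turn.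

## Retrosynthetic reasoning

**Acyl C1–O bond of the pyranone (22 to 21, then 20).** The ring is opened at the lactone bond, giving the δ-hydroxy-β-keto tert-butyl ester 21. This is the bond that closes most readily in the forward direction (six-membered, acid-mediated), and cutting it removes the acidic enol from all earlier steps. The four hydroxyls of 21 are masked as silyl ethers in 20 so that the preceding C–C bond formation sees no free OH.

**C2–C3 bond (20 to 19).** C1 and C2 are removed as a two-carbon ester enolate, leaving the methyl ester 19 with C3 at the carboxyl level. A crossed Claisen condensation is the forward reaction; it has to add once and must not enolise the ester towards C4, where loss of the C5 silyloxy group would follow.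

**Protecting-group exchange (19 to 18 to 17).** The tetrasilyl ether 19 comes from the triol ester 18, and 18 from 17, in which C3 and the C7 oxygen are tied in a δ-lactone and the C9 and C11 oxygens in a cyclic carbonate. Both rings are opened by methanolysis in one operation, which returns C3 as a methyl ester.

**C9–O bond (17 to 16 to 15 to 14).** The C9 oxygen is removed to leave the E C8=C9 double bond. In the forward direction it is delivered from the C11 oxygen through a carbonate tether onto an iodonium ion (15 to 16), which sets C9 syn to C11 through a six-membered chair, and the iodine left on C8 is then removed reductively (17). The cut is made here because C9 is the only oxygenated carbon with an existing stereocentre 1,3 to it on the far side of an alkene.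

**Temporary C3–O7 lactone (14 to 13).** For the tether to sit on C11 only, the C7 and C11 hydroxyls of the diol ester 13 must be told apart. Only the C7 hydroxyl can close a six-membered lactone onto the C3 ester, so 13 differentiates itself on lactonisation to 14, with no protecting group added. The lactone also keeps the C7 oxygen from acting as a nucleophile in the iodocyclisation.

**C7–C8 and C10–C11 bonds (13 to 3, 8 and 9).** The central disconnection removes C8–C10 as a three-carbon unit and leaves two aldehydes: 3 (C3–C7, with C5 in place) and decanal 9 (C11–C20). Cutting here places both unequal chain ends in separate, simple fragments and creates C7 and C11 together with the two bonds. The forward reaction, a double allylboration through the γ-borylallylborane made from 8 and a chiral dialkylborane, must add to 3 first and 9 second, override the C5 centre at C7, and give the E alkene with C11 anti to C7.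

**Fragments (3 to 2 to 1; 8 to 4).** Aldehyde 3 is the reduced form of the acid end of half-ester 1, reached by chemoselective reduction and oxidation. The allenylboronate 8 comes from propargyl bromide 4 by metalation, borylation and esterification.

## Alternatives that were turned down

**Alternative 1: two-directional allylic transposition.** The disconnection is at the C5–O and C11–O bonds: the four carbinols are traced to the C2-symmetric tetraol A2, whose inner anti diol (the later C7/C9 pair) is flanked by two primary (E)-allylic alcohols. In the forward key step Re2O7 and an aromatic aldehyde acetal would transpose both allylic hydroxyls through perrhenate esters by [3,3] shifts, and each new secondary oxygen would be captured with its neighbour as a 2-phenyl-1,3-dioxane, equilibrating to the all-equatorial bis-acetal A1.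
- For: two stereocentres are set in one catalytic, self-correcting operation, and the syn,anti,syn pattern fits exactly.
- Against: the target is not symmetric. The two vinyl groups of A1 are equivalent, yet one must be lengthened and reduced to C12–C20 and the other oxidised and extended to C1–C4, so a statistical mono-functionalisation is unavoidable. A2 itself needs an enantioselective synthesis, and the benzylidene acetals must come off late, next to the pyranone.
- Comparison: it is stronger in how C5 and C11 are controlled (thermodynamic, no stoichiometric chiral reagent). The chosen route instead brings the two different ends in as two different aldehydes and forms two skeletal bonds in the flask that sets two stereocentres.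

**Alternative 2: desymmetrising Baeyer–Villiger oxidation.** Six ring carbons of the meso ketone A4 (from a cheap achiral aromatic feedstock by hydrogenation, silylation and oxidation) would become C7–C12. Enantioselective oxygen insertion (a monooxygenase with O2 and NADPH, or Sc(OTf)3 with a chiral ligand and a peracid) would cut C7–C12 and give the oxepanone A3 with C9 and C11 fixed.
- For: the cheapest starting material, absolute configuration from a meso compound by catalysis, and two differentiated termini.
- Against: C12 is a plain CH2 in the target, so the new C12–O bond must be traded for a C–C bond to an octyl unit. C7 arrives at the carboxyl level, so the C7 stereocentre and the whole C1–C6 part including C5 still need a separate sequence. Selectivity of insertion into a 3,5-bis-silyloxy ketone is uncertain, and the β-silyloxy lactone can eliminate.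
- Comparison: it is stronger in the origin of chirality, but it addresses two of four stereocentres and none of the difficult C–C bonds. The chosen key step gives 13, in which every carbon from C3 to C20 is in place.

**Alternative 3: epoxide carbonylation to a β-lactone.** The disconnection is at C3–C4 (C3 from CO) and the acyl C3–O bond. The terminal epoxide A6 would take up CO under [(salph)Al(THF)2][Co(CO)4] catalysis (ring opening at C4 by the cobaltate, CO insertion, closure) to give the β-lactone A5 with C5 retained.
- For: it is atom-economic, and A5 is an activated acyl donor whose opening by an acetate enolate would give the δ-hydroxy-β-keto ester with the C5 hydroxyl already free. On this last stage it is stronger than the chosen end game, which has to unmask C5 by global desilylation.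
- Against: it is an end-game device. A6 already contains C5, C7, C9 and C11, so the whole stereotetrad must be made first by other means. The C3–C4 bond it forms is one the chosen route buys ready-made in 1. Pressurised CO and an air-sensitive catalyst would be used on a late intermediate, and the enolate could also attack the alkyl carbon of the β-lactone.
- Comparison: the chosen route accepts a less elegant last stage in return for a key step that solves the polyol assembly itself.

Key step: step 4

## Route

Step 1
Reactants: 1 (R)-3-(tert-butyldimethylsilyloxy)-5-methoxy-5-oxopentanoic acid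
Product: 2 methyl (R)-3-(tert-butyldimethylsilyloxy)-5-hydroxypentanoate
Conditions: BH3·SMe2, THF, 0 °C to rt; MeOH
Reagents that add atoms: none
Why: Borane reduces the carboxylic acid through its acyloxyborane much faster than it touches the methyl ester, so only the acid end should become CH2OH; the C5 stereocentre and the silyl ether are not involved, and 2 is used without heating to avoid closure to the valerolactone.

Step 2
Reactants: 2 methyl (R)-3-(tert-butyldimethylsilyloxy)-5-hydroxypentanoate
Product: 3 methyl (R)-3-(tert-butyldimethylsilyloxy)-5-oxopentanoate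
Conditions: TEMPO (cat.), PhI(OAc)2, CH2Cl2, rt
Reagents that add atoms: none
Why: Oxoammonium (TEMPO) oxidation stops at the aldehyde and runs without base, which should keep the β-silyloxy aldehyde from eliminating; C5 is untouched.

Step 3
Reactants: 4 propargyl bromide (3-bromoprop-1-yne)
Product: 8 2-(propa-1,2-dien-1-yl)-1,3,2-dioxaborinane, via allenylmagnesium bromide 5 (not isolated), via bromomagnesium allenyl(trimethoxy)borate 6 (not isolated), via allenylboronic acid 7 (not isolated)
Conditions: Mg, HgCl2 (cat.), Et2O, 0 °C; B(OMe)3, −78 °C; aq. HCl; HO(CH2)3OH, MgSO4, CH2Cl2, rt; distillation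
Reagents that add atoms: trimethyl borate COB(OC)OC; propane-1,3-diol OCCCO
Why: Grignard formation from propargyl bromide gives the allenyl magnesium species, which is borylated by trimethyl borate at low temperature; acid hydrolysis and boronic acid esterification with the diol should give the distillable allenylboronate.

Step 4
Reactants: 3 methyl (R)-3-(tert-butyldimethylsilyloxy)-5-oxopentanoate; 8 2-(propa-1,2-dien-1-yl)-1,3,2-dioxaborinane; 9 decanal
Product: 13 methyl (3R,5S,6E,9S)-3-(tert-butyldimethylsilyloxy)-5,9-dihydroxyoctadec-6-enoate, via (E)-γ-borylallyl-diisopinocampheylborane 10 (not isolated), via anti β-borinyloxy allylboronate 11 (not isolated), via bis-O-borylated diol ester 12 (not isolated)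
Conditions: (+)-(Ipc)2BH [(lIpc)2BH, from (−)-α-pinene and BH3·SMe2], 8, toluene, −25 to 0 °C; 3, −78 °C; 9, −78 °C to rt; aq. NaHCO3, H2O2, 0 °C to rt
Reagents that add atoms: none
Why: (Ipc)2BH adds across the terminal C=C of the allene in 8 (boron to CH2, hydrogen to the central carbon) and 1,3-boratropic equilibration should leave the E isomer 10, a three-carbon unit with a reactive dialkylborane at one end and an unreactive boronate at the other. At −78 °C only the dialkylborane end reacts: it allylates 3 through a Zimmerman–Traxler chair with the aldehyde chain and the E boronate substituent both equatorial, forming C7–C8 and giving the anti adduct 11 with C7 and the boron-bearing C8 defined. The isopinocampheyl groups from (−)-α-pinene direct the allyl unit to the Re face of the aldehyde, which sets C7 as S (syn to the C5 silyloxy group); β-silyloxy aldehydes exert only weak 1,3-induction in closed transition states, so reagent control should prevail over the resident C5 centre. On warming with 9 the α-substituted allylboronate 11 reacts through a second chair in which the C8 substituent is equatorial on the small, unsubstituted dioxaborinane; this forms C10–C11, makes C8=C9 E and transfers the C8 configuration to C11 (S), the boron leaving C8 on the face where the new bond forms (12). No ring of the carbon skeleton is closed; the only rings are the two transient six-membered boron chairs. The closest known reaction type is the one-pot double allylboration of two aldehydes with (E)-γ-boryl-allyl-diisopinocampheylboranes, which gives (E)-1,5-anti-2-ene-1,5-diols. The step needs the right order of addition (secured by the far higher reactivity of the borane end, with 3 limiting and 9 in excess), chemoselectivity (allylboranes do not add to the methyl ester) and E over Z (secured by the unhindered boronate ester); oxidative work-up cleaves the B–O and B–C bonds and releases 13.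

Step 5
Reactants: 13 methyl (3R,5S,6E,9S)-3-(tert-butyldimethylsilyloxy)-5,9-dihydroxyoctadec-6-enoate
Product: 14 (4R,6S)-4-(tert-butyldimethylsilyloxy)-6-[(1E,4S)-4-hydroxytridec-1-en-1-yl]oxan-2-one
Conditions: PPTS (cat.), toluene, 60 °C
Reagents that add atoms: none
Why: Acid-catalysed intramolecular transesterification (lactonisation): only the C7 hydroxyl is δ to the ester and can close a six-membered ring, whereas the C11 hydroxyl would need a ten-membered one, so the two hydroxyls are told apart without a protecting group; no stereocentre changes and the trans lactone results.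

Step 6
Reactants: 14 (4R,6S)-4-(tert-butyldimethylsilyloxy)-6-[(1E,4S)-4-hydroxytridec-1-en-1-yl]oxan-2-one
Product: 15 tert-butyl (1E,4S)-1-[(2S,4R)-4-(tert-butyldimethylsilyloxy)-6-oxooxan-2-yl]tridec-1-en-4-yl carbonate
Conditions: Boc2O, DMAP, MeCN, rt
Reagents that add atoms: di-tert-butyl dicarbonate CC(C)(C)OC(=O)OC(=O)OC(C)(C)C
Why: DMAP-catalysed acylation of the only free hydroxyl (C11) gives the mixed carbonate that will serve as the tethered oxygen nucleophile; C11 keeps its configuration.

Step 7
Reactants: 15 tert-butyl (1E,4S)-1-[(2S,4R)-4-(tert-butyldimethylsilyloxy)-6-oxooxan-2-yl]tridec-1-en-4-yl carbonate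
Product: 16 (4S,6S)-4-{(R)-iodo[(2S,4R)-4-(tert-butyldimethylsilyloxy)-6-oxooxan-2-yl]methyl}-6-nonyl-1,3-dioxan-2-one
Conditions: IBr, toluene, −85 °C; aq. Na2S2O3
Reagents that add atoms: iodine monobromide IBr
Why: Iodocarbonate cyclisation: the iodonium ion of the C8=C9 double bond is opened at C9 by the carbonyl oxygen of the carbonate in a 6-exo mode through a chair with the nonyl group and the alkene carbon equatorial, which should give the cis-4,6-disubstituted cyclic carbonate (C9 S, syn to C11) after loss of the tert-butyl cation; attack at C9 is also favoured electronically because the lactone oxygen on C7 deactivates C8, and anti addition places iodine on C8.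

Step 8
Reactants: 16 (4S,6S)-4-{(R)-iodo[(2S,4R)-4-(tert-butyldimethylsilyloxy)-6-oxooxan-2-yl]methyl}-6-nonyl-1,3-dioxan-2-one
Product: 17 (4R,6S)-4-{[(2R,4R)-4-(tert-butyldimethylsilyloxy)-6-oxooxan-2-yl]methyl}-6-nonyl-1,3-dioxan-2-one
Conditions: Bu3SnH, AIBN (cat.), toluene, 80 °C
Reagents that add atoms: none
Why: Radical chain dehalogenation: the C8 radical should take hydrogen from the tin hydride faster than it fragments a β C–O bond, so C8 becomes CH2 while C7 and C9 keep their configuration (their descriptors change only because the priorities change).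

Step 9
Reactants: 17 (4R,6S)-4-{[(2R,4R)-4-(tert-butyldimethylsilyloxy)-6-oxooxan-2-yl]methyl}-6-nonyl-1,3-dioxan-2-one
Product: 18 methyl (3R,5R,7S,9S)-3-(tert-butyldimethylsilyloxy)-5,7,9-trihydroxyoctadecanoate
Conditions: K2CO3 (cat.), MeOH, 0 °C to rt
Reagents that add atoms: methanol CO
Why: Methoxide-mediated transesterification removes the cyclic carbonate as dimethyl carbonate and opens the δ-lactone to the methyl ester, the large excess of methanol driving both; 18 is taken on at once so that the C7 hydroxyl does not close back onto the ester.

Step 10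
Reactants: 18 methyl (3R,5R,7S,9S)-3-(tert-butyldimethylsilyloxy)-5,7,9-trihydroxyoctadecanoate
Product: 19 methyl (3R,5R,7S,9S)-3,5,7,9-tetrakis(tert-butyldimethylsilyloxy)octadecanoate
Conditions: TBSOTf, 2,6-lutidine, CH2Cl2, −78 to 0 °C
Reagents that add atoms: tert-butyldimethylsilyl trifluoromethanesulfonate CC(C)(C)[Si](C)(C)OS(=O)(=O)C(F)(F)F
Why: A silyl triflate with a hindered base silylates the three secondary hydroxyls faster than relactonisation can occur; uniform silyl protection also makes any 1,3-silyl shift between the C5 and C7 oxygens in step 9 inconsequential and masks the C7 hydroxyl during the next step.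

Step 11
Reactants: 19 methyl (3R,5R,7S,9S)-3,5,7,9-tetrakis(tert-butyldimethylsilyloxy)octadecanoate
Product: 20 tert-butyl (5R,7R,9S,11S)-5,7,9,11-tetrakis(tert-butyldimethylsilyloxy)-3-oxoicosanoate
Conditions: LiN(iPr)2, tBuOAc, THF, −78 °C; then 19, −78 to −30 °C; aq. NH4Cl
Reagents that add atoms: tert-butyl acetate CC(=O)OC(C)(C)C
Why: Crossed Claisen condensation: the lithium enolate of tert-butyl acetate, which does not self-condense at low temperature, adds to the methyl ester carbon C3 and expels methoxide, forming C2–C3; the product is held as its enolate by the excess base, which should prevent a second addition.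

Step 12
Reactants: 20 tert-butyl (5R,7R,9S,11S)-5,7,9,11-tetrakis(tert-butyldimethylsilyloxy)-3-oxoicosanoate
Product: 21 tert-butyl (5R,7R,9S,11S)-5,7,9,11-tetrahydroxy-3-oxoicosanoate
Conditions: HF (48% aq.), MeCN/CH2Cl2, 0 °C to rt; aq. NaHCO3
Reagents that add atoms: none
Why: Acidic fluoride cleaves the four secondary silyl ethers while leaving the tert-butyl ester intact and, unlike basic fluoride, should not provoke retro-aldol cleavage or β-elimination at the β-hydroxy ketone; 21 is expected to equilibrate reversibly with the hemiketal between the C7 hydroxyl and the C3 ketone.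

Step 13
Reactants: 21 tert-butyl (5R,7R,9S,11S)-5,7,9,11-tetrahydroxy-3-oxoicosanoate
Product: 22 (6R)-4-hydroxy-6-[(2R,4S,6S)-2,4,6-trihydroxypentadecyl]-5,6-dihydro-2H-pyran-2-one
Conditions: TFA, CH2Cl2, 0 °C to rt
Reagents that add atoms: none
Why: Acid-mediated lactonisation of a δ-hydroxy-β-keto tert-butyl ester: the ester loses its tert-butyl group as isobutene while the C5 hydroxyl closes the six-membered ring at C1, and the β-keto lactone enolises to the vinylogous acid, which takes C3 out of the hemiketal equilibrium; no stereocentre is touched.

## Compound list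

1 | (R)-3-(tert-butyldimethylsilyloxy)-5-methoxy-5-oxopentanoic acid | OC(=O)C[C@@H](O[Si](C)(C)C(C)(C)C)CC(=O)OC | starting material
2 | methyl (R)-3-(tert-butyldimethylsilyloxy)-5-hydroxypentanoate | OCC[C@@H](O[Si](C)(C)C(C)(C)C)CC(=O)OC | intermediate
3 | methyl (R)-3-(tert-butyldimethylsilyloxy)-5-oxopentanoate | O=CC[C@@H](O[Si](C)(C)C(C)(C)C)CC(=O)OC | intermediate
4 | propargyl bromide (3-bromoprop-1-yne) | C#CCBr | starting material
5 | allenylmagnesium bromide (propa-1,2-dienylmagnesium bromide) | C=C=C[Mg]Br | intermediate (not isolated)
6 | bromomagnesium trimethoxy(propa-1,2-dienyl)borate | C=C=C[B-](OC)(OC)OC.[Mg+]Br | intermediate (not isolated)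
7 | propa-1,2-dienylboronic acid | C=C=CB(O)O | intermediate (not isolated)
8 | 2-(propa-1,2-dien-1-yl)-1,3,2-dioxaborinane | C=C=CB1OCCCO1 | intermediate
9 | decanal | CCCCCCCCCC=O | starting material
10 | [(2E)-3-(1,3,2-dioxaborinan-2-yl)prop-2-en-1-yl]bis[(1S,2R,3S,5S)-2,6,6-trimethylbicyclo[3.1.1]heptan-3-yl]borane | B(C/C=C/B1OCCCO1)([C@H]1C[C@H]2C[C@@H]([C@@H]1C)C2(C)C)[C@H]1C[C@H]2C[C@@H]([C@@H]1C)C2(C)C | intermediate (not isolated)
11 | methyl (3R,5S,6R)-5-[bis(isopinocampheyl)boranyloxy]-3-(tert-butyldimethylsilyloxy)-6-(1,3,2-dioxaborinan-2-yl)oct-7-enoate (5,6-anti) | C=C[C@@H](B1OCCCO1)[C@@H](OB([C@H]1C[C@H]2C[C@@H]([C@@H]1C)C2(C)C)[C@H]1C[C@H]2C[C@@H]([C@@H]1C)C2(C)C)C[C@@H](O[Si](C)(C)C(C)(C)C)CC(=O)OC | intermediate (not isolated)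
12 | methyl (3R,5S,6E,9S)-5-[bis(isopinocampheyl)boranyloxy]-3-(tert-butyldimethylsilyloxy)-9-(1,3,2-dioxaborinan-2-yloxy)octadec-6-enoate | CCCCCCCCC[C@H](OB1OCCCO1)C/C=C/[C@@H](OB([C@H]1C[C@H]2C[C@@H]([C@@H]1C)C2(C)C)[C@H]1C[C@H]2C[C@@H]([C@@H]1C)C2(C)C)C[C@@H](O[Si](C)(C)C(C)(C)C)CC(=O)OC | intermediate (not isolated)
13 | methyl (3R,5S,6E,9S)-3-(tert-butyldimethylsilyloxy)-5,9-dihydroxyoctadec-6-enoate | CCCCCCCCC[C@H](O)C/C=C/[C@@H](O)C[C@@H](O[Si](C)(C)C(C)(C)C)CC(=O)OC | intermediate
14 | (4R,6S)-4-(tert-butyldimethylsilyloxy)-6-[(1E,4S)-4-hydroxytridec-1-en-1-yl]oxan-2-one | CCCCCCCCC[C@H](O)C/C=C/[C@@H]1C[C@@H](O[Si](C)(C)C(C)(C)C)CC(=O)O1 | intermediate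
15 | tert-butyl (1E,4S)-1-[(2S,4R)-4-(tert-butyldimethylsilyloxy)-6-oxooxan-2-yl]tridec-1-en-4-yl carbonate | CCCCCCCCC[C@H](OC(=O)OC(C)(C)C)C/C=C/[C@@H]1C[C@@H](O[Si](C)(C)C(C)(C)C)CC(=O)O1 | intermediate
16 | (4S,6S)-4-{(R)-iodo[(2S,4R)-4-(tert-butyldimethylsilyloxy)-6-oxooxan-2-yl]methyl}-6-nonyl-1,3-dioxan-2-one | CCCCCCCCC[C@H]1C[C@@H]([C@H](I)[C@@H]2C[C@@H](O[Si](C)(C)C(C)(C)C)CC(=O)O2)OC(=O)O1 | intermediate
17 | (4R,6S)-4-{[(2R,4R)-4-(tert-butyldimethylsilyloxy)-6-oxooxan-2-yl]methyl}-6-nonyl-1,3-dioxan-2-one | CCCCCCCCC[C@H]1C[C@@H](C[C@@H]2C[C@@H](O[Si](C)(C)C(C)(C)C)CC(=O)O2)OC(=O)O1 | intermediate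
18 | methyl (3R,5R,7S,9S)-3-(tert-butyldimethylsilyloxy)-5,7,9-trihydroxyoctadecanoate | CCCCCCCCC[C@H](O)C[C@H](O)C[C@@H](O)C[C@@H](O[Si](C)(C)C(C)(C)C)CC(=O)OC | intermediate
19 | methyl (3R,5R,7S,9S)-3,5,7,9-tetrakis(tert-butyldimethylsilyloxy)octadecanoate | CCCCCCCCC[C@H](O[Si](C)(C)C(C)(C)C)C[C@H](O[Si](C)(C)C(C)(C)C)C[C@@H](O[Si](C)(C)C(C)(C)C)C[C@@H](O[Si](C)(C)C(C)(C)C)CC(=O)OC | intermediate
20 | tert-butyl (5R,7R,9S,11S)-5,7,9,11-tetrakis(tert-butyldimethylsilyloxy)-3-oxoicosanoate | CCCCCCCCC[C@H](O[Si](C)(C)C(C)(C)C)C[C@H](O[Si](C)(C)C(C)(C)C)C[C@@H](O[Si](C)(C)C(C)(C)C)C[C@@H](O[Si](C)(C)C(C)(C)C)CC(=O)CC(=O)OC(C)(C)C | intermediate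
21 | tert-butyl (5R,7R,9S,11S)-5,7,9,11-tetrahydroxy-3-oxoicosanoate | CCCCCCCCC[C@H](O)C[C@H](O)C[C@@H](O)C[C@@H](O)CC(=O)CC(=O)OC(C)(C)C | intermediate
22 | (6R)-4-hydroxy-6-[(2R,4S,6S)-2,4,6-trihydroxypentadecyl]-5,6-dihydro-2H-pyran-2-one | CCCCCCCCC[C@H](O)C[C@H](O)C[C@@H](O)C[C@@H]1CC(O)=CC(=O)O1 | target

## Step count and least certain steps

Total: 13 steps. Longest linear sequence: 12 steps (1 to 22 through steps 1, 2 and 4–13); the boronate 8 is made in one step from 4.

**Step 4 (key step).** The first allylboration may be less selective than planned, either because the reagent meets a mismatched C5 centre or because 10 is not purely E, which would lead to the syn adduct. The second allylboration is slow and may lose E selectivity, and 10 may add twice to the same aldehyde.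
Fallback, from 3 and 9, returning at 13: the C8=C9 bond is made by cross-metathesis and the two carbinols by separate reagent-controlled steps. Decanal 9 is allylated with B-allyl-(Ipc)2B of the same (−)-α-pinene series to give (S)-tridec-1-en-4-ol F1. Aldehyde 3 takes up CH2=CHMgBr at −78 °C to give methyl (3R)-3-(tert-butyldimethylsilyloxy)-5-hydroxyhept-6-enoate F2 as a mixture of C5 epimers, and Dess–Martin oxidation gives methyl (3R)-3-(tert-butyldimethylsilyloxy)-5-oxohept-6-enoate F3. Cross-metathesis of F3 with F1 (second-generation Hoveyda–Grubbs catalyst) should give the E enone methyl (3R,6E,9S)-3-(tert-butyldimethylsilyloxy)-9-hydroxy-5-oxooctadec-6-enoate F4. Corey–Bakshi–Shibata reduction of F4 with the (R)-2-methyl-oxazaborolidine and catecholborane sets C7 and gives 13.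

**Step 7.** The face of the alkene attacked may be decided in part by the allylic C7 stereocentre and not only by the chair of the tether, which would erode the syn relation of C9 to C11. Attack at C8 (seven-membered carbonate) is the other possible failure.
Fallback, from 14, returning at 18: the C9 oxygen is introduced as a ketone and its configuration set by reduction. Wacker oxidation of 14 (PdCl2 (cat.), CuCl, O2, DMF/H2O) should place the carbonyl on C9, the carbon remote from the electron-withdrawing lactone oxygen, giving (4R,6S)-4-(tert-butyldimethylsilyloxy)-6-[(4S)-4-hydroxy-2-oxotridecyl]oxan-2-one F5. Narasaka–Prasad reduction (Et2BOMe, NaBH4, THF/MeOH, −78 °C), directed by the C11 hydroxyl, gives the syn diol (4R,6R)-4-(tert-butyldimethylsilyloxy)-6-[(2S,4S)-2,4-dihydroxytridecyl]oxan-2-one F6, and methanolysis of its lactone (K2CO3, MeOH) gives 18.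

**Step 11.** The ester enolate may act as a base towards the hindered ester 19; enolisation towards C4 would be followed by loss of the C5 silyloxy group, and addition to the crowded ester carbonyl may be slow.
Fallback, from 19, returning at 20: the acylation is replaced by an aldol addition and an oxidation. Reduction of 19 with iBu2AlH at −78 °C gives the aldehyde (3R,5R,7S,9S)-3,5,7,9-tetrakis(tert-butyldimethylsilyloxy)octadecanal F7. The lithium enolate of tert-butyl acetate adds to it to give tert-butyl 3-hydroxy-5,7,9,11-tetrakis(tert-butyldimethylsilyloxy)icosanoate F8 (C3 epimers, both usable), and Dess–Martin oxidation of F8 gives 20.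

**Step 13.** In acid the C3/C7 hemiketal of 21 may lose water to a cyclic enol ether, and if the tert-butyl ester is cleaved before the ring closes, the β-keto acid may decarboxylate.
Fallback, from 21, returning at 22: the ring is closed under neutral conditions. Heating 21 in dilute toluene at about 105 °C should expel tert-butanol and form the acylketene (5R,7R,9S,11S)-5,7,9,11-tetrahydroxy-3-oxoicos-1-en-1-one F9, which is trapped by the C5 hydroxyl (the only one that can form a six-membered ring) to give 22.

## Further compounds

F1 | step 4 | (S)-tridec-1-en-4-ol | CCCCCCCCC[C@H](O)CC=C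
F2 | step 4 | methyl (3R)-3-(tert-butyldimethylsilyloxy)-5-hydroxyhept-6-enoate (both C5 epimers) | C=CC(O)C[C@@H](O[Si](C)(C)C(C)(C)C)CC(=O)OC
F3 | step 4 | methyl (3R)-3-(tert-butyldimethylsilyloxy)-5-oxohept-6-enoate | C=CC(=O)C[C@@H](O[Si](C)(C)C(C)(C)C)CC(=O)OC
F4 | step 4 | methyl (3R,6E,9S)-3-(tert-butyldimethylsilyloxy)-9-hydroxy-5-oxooctadec-6-enoate | CCCCCCCCC[C@H](O)C/C=C/C(=O)C[C@@H](O[Si](C)(C)C(C)(C)C)CC(=O)OC
F5 | step 7 | (4R,6S)-4-(tert-butyldimethylsilyloxy)-6-[(4S)-4-hydroxy-2-oxotridecyl]oxan-2-one | CCCCCCCCC[C@H](O)CC(=O)C[C@@H]1C[C@@H](O[Si](C)(C)C(C)(C)C)CC(=O)O1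
F6 | step 7 | (4R,6R)-4-(tert-butyldimethylsilyloxy)-6-[(2S,4S)-2,4-dihydroxytridecyl]oxan-2-one | CCCCCCCCC[C@H](O)C[C@H](O)C[C@@H]1C[C@@H](O[Si](C)(C)C(C)(C)C)CC(=O)O1
F7 | step 11 | (3R,5R,7S,9S)-3,5,7,9-tetrakis(tert-butyldimethylsilyloxy)octadecanal | CCCCCCCCC[C@H](O[Si](C)(C)C(C)(C)C)C[C@H](O[Si](C)(C)C(C)(C)C)C[C@@H](O[Si](C)(C)C(C)(C)C)C[C@@H](O[Si](C)(C)C(C)(C)C)CC=O
F8 | step 11 | tert-butyl 3-hydroxy-5,7,9,11-tetrakis(tert-butyldimethylsilyloxy)icosanoate (C3 epimers; C5, C7, C9 and C11 as in 19) | CCCCCCCCC[C@H](O[Si](C)(C)C(C)(C)C)C[C@H](O[Si](C)(C)C(C)(C)C)C[C@@H](O[Si](C)(C)C(C)(C)C)C[C@@H](O[Si](C)(C)C(C)(C)C)CC(O)CC(=O)OC(C)(C)C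
F9 | step 13 | (5R,7R,9S,11S)-5,7,9,11-tetrahydroxy-3-oxoicos-1-en-1-one (acylketene) | CCCCCCCCC[C@H](O)C[C@H](O)C[C@@H](O)C[C@@H](O)CC(=O)C=C=O
A1 | alternative 1 | C2-symmetric 3,5:7,9-bis(benzylidene acetal) of syn,anti,syn-undeca-1,10-diene-3,5,7,9-tetraol | C=C[C@H]1C[C@@H](C[C@@H]2C[C@H](C=C)O[C@H](c3ccccc3)O2)O[C@@H](c3ccccc3)O1
A2 | alternative 1 | (2E,5S,7S,9E)-undeca-2,9-diene-1,5,7,11-tetraol | OC/C=C/C[C@H](O)C[C@@H](O)C/C=C/CO
A3 | alternative 2 | (4S,6R)-4,6-bis(tert-butyldimethylsilyloxy)oxepan-2-one | C1[C@H](O[Si](C)(C)C(C)(C)C)C[C@H](O[Si](C)(C)C(C)(C)C)CC(=O)O1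
A4 | alternative 2 | cis-3,5-bis(tert-butyldimethylsilyloxy)cyclohexanone (meso) | O=C1C[C@@H](O[Si](C)(C)C(C)(C)C)C[C@@H](O[Si](C)(C)C(C)(C)C)C1
A5 | alternative 3 | β-lactone (4-substituted oxetan-2-one) holding C3, C4 and C5, with C7 silyl ether and C9/C11 acetonide | CCCCCCCCC[C@H]1C[C@@H](C[C@@H](O[Si](C)(C)C(C)(C)C)C[C@@H]2CC(=O)O2)OC(C)(C)O1
A6 | alternative 3 | terminal C4–C5 epoxide with C7 silyl ether and C9/C11 acetonide | CCCCCCCCC[C@H]1C[C@@H](C[C@@H](O[Si](C)(C)C(C)(C)C)C[C@@H]2CO2)OC(C)(C)O1
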